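**Retrosynthetic overview**

1. Target 21 ← 20/19: the C15 acid comes from a silyl-protected primary alcohol and the angelate from Yamaguchi acylation of the neopentyl C18 hydroxyl. Before that, diol 16 (8-OH and axial C17 methyl) comes from Markovnikov hydration of the C8(17) olefin of 15, and the C3 methylene of 15 from radical deoxygenation through a temporary 3,18-cyclic thionocarbonate.
2. Key disconnection: the ring A bond C4–C5 and, in the same cascade, the ring B bond C9–C10, by Cp2TiCl-mediated radical bicyclisation of the acyclic (2R,3R)-epoxy alcohol 11. The oxygen on C3 is a temporary handle that carries the absolute configuration and is removed in steps 10–11.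
3. Enabling feature: rings A and B are a head-to-tail isoprenoid array in which C4, C10 and C8 are methyl-bearing and 1,5-related, so each ring-closing bond joins a fully substituted carbon to a CH. The oxygen on C18, bound to quaternary C4, makes the open-chain terminus an (E)-allylic alcohol that can be epoxidised selectively and whose hydroxyl can chelate titanium.
4. Triene 10 ← allyl sulfone alkylation and desulfonylation joining C6–C7: hydroxy sulfone 3 (from geranyl bromide 1) plus allylic bromide 7 (from (S)-citronellol 4, which supplies C13).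
5. Ring order: ring A first (C4–C5), ring B second (C9–C10), both in step 9; the precursor is acyclic.

Key step: step 9

Remark: locants in the prose are labdane locants (C4 = ring A quaternary carbon bearing the methyl C19 and the CH2O carbon C18; C10 = angular carbon bearing C20; C8 bears C17; C9 bears the chain C11–C15 with C16 on C13). Compounds 1, 4, 17 and D-(−)-diethyl tartrate are assumed to be purchased.

**Route**

Step 1
Reactants: 1 geranyl bromide
Product: 2 geranyl phenyl sulfone
Conditions: PhSO2Na, DMF, rt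
Reagents that add atoms: sodium benzenesulfinate, [Na+].[O-]S(=O)c1ccccc1
Why: SN2 alkylation of the sulfinate at sulfur by the primary allylic bromide should give the allyl sulfone with the E olefin untouched.

Step 2
Reactants: 2 geranyl phenyl sulfone
Product: 3 (2E,6E)-2,6-dimethyl-8-(phenylsulfonyl)octa-2,6-dien-1-ol
Conditions: SeO2 (0.1 equiv), t-BuOOH (3 equiv), salicylic acid (0.1 equiv), CH2Cl2, 0 °C to rt
Reagents that add atoms: selenium dioxide, O=[Se]=O (catalytic oxygen carrier, re-oxidised by tert-butyl hydroperoxide, CC(C)(C)OO)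
Why: Catalytic SeO2 allylic oxidation (ene reaction, then [2,3]-sigmatropic shift) should hydroxylate the E-methyl of the electron-rich terminal olefin, the olefin next to the sulfonyl group being deactivated, and give the E allylic alcohol.

Step 3
Reactants: 4 (S)-citronellol
Product: 5 tert-butyl{[(3S)-3,7-dimethyloct-6-en-1-yl]oxy}diphenylsilane
Conditions: TBDPSCl, imidazole, CH2Cl2, 0 °C to rt
Reagents that add atoms: tert-butyl(chloro)diphenylsilane, CC(C)(C)[Si](Cl)(c1ccccc1)c1ccccc1
Why: Standard silylation protects the future C15 oxygen with a group that should survive organolithium, hydride, radical and mild acid conditions.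

Step 4
Reactants: 5 tert-butyl{[(3S)-3,7-dimethyloct-6-en-1-yl]oxy}diphenylsilane
Product: 6 (2E,6S)-8-[(tert-butyldiphenylsilyl)oxy]-2,6-dimethyloct-2-en-1-ol
Conditions: SeO2 (0.1 equiv), t-BuOOH (3 equiv), salicylic acid (0.1 equiv), CH2Cl2, 0 °C to rt
Reagents that add atoms: selenium dioxide, O=[Se]=O (catalytic oxygen carrier, re-oxidised by tert-butyl hydroperoxide, CC(C)(C)OO)
Why: The same E-selective SeO2 allylic oxidation should functionalise the E-methyl of the isopropylidene group, which becomes C7, and fixes the E geometry of the future C8=C9 olefin.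

Step 5
Reactants: 6 (2E,6S)-8-[(tert-butyldiphenylsilyl)oxy]-2,6-dimethyloct-2-en-1-ol
Product: 7 {[(3S,6E)-8-bromo-3,7-dimethyloct-6-en-1-yl]oxy}(tert-butyl)diphenylsilane
Conditions: CBr4, PPh3, CH2Cl2, 0 °C
Reagents that add atoms: carbon tetrabromide, BrC(Br)(Br)Br
Why: The Appel reaction should convert the primary allylic alcohol into the bromide by SN2 displacement without allylic transposition or loss of olefin geometry.

Step 6
Reactants: 3 (2E,6E)-2,6-dimethyl-8-(phenylsulfonyl)octa-2,6-dien-1-ol; 7 {[(3S,6E)-8-bromo-3,7-dimethyloct-6-en-1-yl]oxy}(tert-butyl)diphenylsilane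
Product: 9 (2E,6E,10E,14S)-16-[(tert-butyldiphenylsilyl)oxy]-2,6,10,14-tetramethyl-8-(phenylsulfonyl)hexadeca-2,6,10-trien-1-ol (both C8 epimers), via dilithiated sulfone 8 (not isolated)
Conditions: n-BuLi (2.1 equiv), THF–DMPU, −78 °C; then 7, −78 to −20 °C; H2O
Reagents that add atoms: none
Why: In the O,C-dianion the α-sulfonyl carbanion is far more nucleophilic than the lithium alkoxide and should displace the primary allylic bromide at its α-carbon (allyl sulfone alkylation), joining C6 to C7 with all olefin geometries retained; the unselective sulfone-bearing stereocentre is erased in step 7.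

Step 7
Reactants: 9 (2E,6E,10E,14S)-16-[(tert-butyldiphenylsilyl)oxy]-2,6,10,14-tetramethyl-8-(phenylsulfonyl)hexadeca-2,6,10-trien-1-ol
Product: 10 (2E,6E,10E,14S)-16-[(tert-butyldiphenylsilyl)oxy]-2,6,10,14-tetramethylhexadeca-2,6,10-trien-1-ol
Conditions: PdCl2(dppp) (5 mol %), LiBHEt3 (3 equiv), THF, 0 °C
Reagents that add atoms: none
Why: Zerovalent palladium should ionise the allylic sulfone to a π-allyl complex that takes hydride at its less substituted terminus (the former sulfone carbon), so the trisubstituted E olefin stays in place.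

Step 8
Reactants: 10 (2E,6E,10E,14S)-16-[(tert-butyldiphenylsilyl)oxy]-2,6,10,14-tetramethylhexadeca-2,6,10-trien-1-ol
Product: 11 [(2R,3R)-3-{(3E,7E,11S)-13-[(tert-butyldiphenylsilyl)oxy]-3,7,11-trimethyltrideca-3,7-dien-1-yl}-2-methyloxiran-2-yl]methanol
Conditions: Ti(OiPr)4 (10 mol %), D-(−)-diethyl tartrate (12 mol %), t-BuOOH, 4 Å MS, CH2Cl2, −20 °C
Reagents that add atoms: tert-butyl hydroperoxide, CC(C)(C)OO
Why: Sharpless asymmetric epoxidation should act only on the hydroxyl-bearing olefin, and the D-(−)-tartrate ligand should deliver oxygen to the face that gives the (2R,3R)-epoxide, setting the C3 configuration that later fixes the absolute sense of the bicyclisation.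

Step 9
Reactants: 11 [(2R,3R)-3-{(3E,7E,11S)-13-[(tert-butyldiphenylsilyl)oxy]-3,7,11-trimethyltrideca-3,7-dien-1-yl}-2-methyloxiran-2-yl]methanol
Product: 12 (1S,2R,4aS,5R,8aS)-5-{(3S)-5-[(tert-butyldiphenylsilyl)oxy]-3-methylpentyl}-1-(hydroxymethyl)-1,4a-dimethyl-6-methylidenedecahydronaphthalen-2-ol
Conditions: Cp2TiCl2 (2.5 equiv), Mn dust (8 equiv), THF, rt; green Cp2TiCl solution added slowly to 11 (0.02 M in THF); then 1 M HCl
Reagents that add atoms: none
Why: Cp2TiCl (trivalent titanium, made in the flask) should open the epoxide homolytically to the tertiary C4 radical with a titanium alkoxide on C3; this radical adds to C5 of the C5=C10 olefin to close ring A (6-endo-trig), the tertiary C10 radical adds to C9 of the C8=C9 olefin to close ring B (6-endo-trig), and the tertiary C8 radical is intercepted by a second Cp2TiCl and loses a hydrogen from C17 to give the exocyclic olefin. The closest known reaction type is the Cp2TiCl-mediated radical cyclisation of epoxypolyprenes (Nugent–RajanBabu-type epoxide opening followed by a polyene cascade), which is established for decalins of the labdane type. C5, C10 and C9 should be set by the chair–chair transition state of the two E olefins (trans ring fusion, C11 equatorial and cis to the C10 methyl), and the absolute sense by the C3 stereocentre from step 8, whose titanoxy group sits equatorial. C4 should be set by a six-membered chelate between the titanium on O3 and the free C18 hydroxyl, which holds C18 anti to C2 so that CH2OH ends equatorial and the methyl axial, the arrangement the E epoxide already has. The step needs opening toward C4 (secured by the trisubstituted epoxide), endo rather than exo closure (secured by the methyl groups on C10 and C8, which make attack at the CH terminus less hindered and tertiary-radical-forming) and a stop after two rings (secured by the saturated C11–C15 chain and by slow addition, which keeps Cp2TiCl scarce until the C8 radical is reached).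

Step 10
Reactants: 12 (1S,2R,4aS,5R,8aS)-5-{(3S)-5-[(tert-butyldiphenylsilyl)oxy]-3-methylpentyl}-1-(hydroxymethyl)-1,4a-dimethyl-6-methylidenedecahydronaphthalen-2-ol
Product: 13 3,18-cyclic thionocarbonate of 12 (1,3-dioxane-2-thione trans-fused to ring A across C3–C4)
Conditions: 1,1′-thiocarbonyldiimidazole, DMAP (cat.), toluene, 90 °C
Reagents that add atoms: 1,1′-thiocarbonyldiimidazole, S=C(n1ccnc1)n1ccnc1
Why: The primary hydroxyl should be thioacylated first and the neighbouring equatorial C3 hydroxyl should then close the strain-free six-membered cyclic thionocarbonate, as for diequatorial 1,3-diols.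

Step 11
Reactants: 13 3,18-cyclic thionocarbonate of 12
Product: 15 [(1S,4aS,5R,8aS)-5-{(3S)-5-[(tert-butyldiphenylsilyl)oxy]-3-methylpentyl}-1,4a-dimethyl-6-methylidenedecahydronaphthalen-1-yl]methanol, via stannyl thiolcarbonate 14 (not isolated)
Conditions: Bu3SnH, AIBN (cat.), toluene, 110 °C; then K2CO3, MeOH–H2O, rt
Reagents that add atoms: none
Why: In this Barton–McCombie deoxygenation of a cyclic thionocarbonate the stannyl radical adds to sulfur and the ring should fragment at the C3–O bond (secondary radical) rather than at C18–O (primary radical), so C3 becomes CH2 and mild hydrolysis of the remaining thiolcarbonate frees the C18 hydroxyl.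

Step 12
Reactants: 15 [(1S,4aS,5R,8aS)-5-{(3S)-5-[(tert-butyldiphenylsilyl)oxy]-3-methylpentyl}-1,4a-dimethyl-6-methylidenedecahydronaphthalen-1-yl]methanol
Product: 16 (1S,2S,4aS,5S,8aR)-1-{(3S)-5-[(tert-butyldiphenylsilyl)oxy]-3-methylpentyl}-5-(hydroxymethyl)-2,5,8a-trimethyldecahydronaphthalen-2-ol
Conditions: Co(acac)2 (20 mol %), PhSiH3, O2 (1 atm), THF–i-PrOH, 0 °C to rt
Reagents that add atoms: dioxygen, O=O
Why: In this Mukaiyama hydration a hydrogen atom is transferred to C17, and the planar tertiary C8 radical should take up dioxygen on the face opposite the axial C10 methyl, which gives the equatorial hydroxyl and the axial C17 methyl after in situ reduction of the peroxide.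

Step 13
Reactants: 16 (1S,2S,4aS,5S,8aR)-1-{(3S)-5-[(tert-butyldiphenylsilyl)oxy]-3-methylpentyl}-5-(hydroxymethyl)-2,5,8a-trimethyldecahydronaphthalen-2-ol; 17 angelic acid
Product: 19 [(1S,4aR,5S,6S,8aS)-5-{(3S)-5-[(tert-butyldiphenylsilyl)oxy]-3-methylpentyl}-6-hydroxy-1,4a,6-trimethyldecahydronaphthalen-1-yl]methyl (2Z)-2-methylbut-2-enoate, via mixed anhydride 18 (not isolated)
Conditions: 17, 2,4,6-trichlorobenzoyl chloride, Et3N, toluene, rt; then 16, 80 °C
Reagents that add atoms: none
Why: Yamaguchi esterification through the mixed anhydride, run without DMAP, is the standard way to attach angelic acid without Z to E isomerisation and should acylate only the primary C18 hydroxyl, the tertiary C8 hydroxyl being inert.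

Step 14
Reactants: 19 [(1S,4aR,5S,6S,8aS)-5-{(3S)-5-[(tert-butyldiphenylsilyl)oxy]-3-methylpentyl}-6-hydroxy-1,4a,6-trimethyldecahydronaphthalen-1-yl]methyl (2Z)-2-methylbut-2-enoate
Product: 20 [(1S,4aR,5S,6S,8aS)-6-hydroxy-5-[(3S)-5-hydroxy-3-methylpentyl]-1,4a,6-trimethyldecahydronaphthalen-1-yl]methyl (2Z)-2-methylbut-2-enoate
Conditions: TBAF, AcOH (1:1), THF, rt
Reagents that add atoms: none
Why: Acetic acid-buffered fluoride should cleave the silyl ether without basic conditions that could isomerise or transfer the angelate.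

Step 15
Reactants: 20 [(1S,4aR,5S,6S,8aS)-6-hydroxy-5-[(3S)-5-hydroxy-3-methylpentyl]-1,4a,6-trimethyldecahydronaphthalen-1-yl]methyl (2Z)-2-methylbut-2-enoate
Product: 21 (3S)-5-[(1S,2S,4aS,5S,8aR)-2-hydroxy-2,5,8a-trimethyl-5-({[(2Z)-2-methylbut-2-enoyl]oxy}methyl)decahydronaphthalen-1-yl]-3-methylpentanoic acid
Conditions: TEMPO (0.2 equiv), PhI(OAc)2 (2.5 equiv), MeCN–H2O, rt
Reagents that add atoms: water, O
Why: The oxoammonium oxidation should take the only primary alcohol through the aldehyde hydrate to the acid, while the tertiary alcohol and the electron-poor angelate olefin do not react.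

**Compound list**

1 | geranyl bromide, (2E)-1-bromo-3,7-dimethylocta-2,6-diene | CC(C)=CCC/C(C)=C/CBr | starting material
2 | geranyl phenyl sulfone, {[(2E)-3,7-dimethylocta-2,6-dien-1-yl]sulfonyl}benzene | CC(C)=CCC/C(C)=C/CS(=O)(=O)c1ccccc1 | intermediate
3 | (2E,6E)-2,6-dimethyl-8-(phenylsulfonyl)octa-2,6-dien-1-ol | OC/C(C)=C/CC/C(C)=C/CS(=O)(=O)c1ccccc1 | intermediate
4 | (S)-citronellol, (3S)-3,7-dimethyloct-6-en-1-ol | CC(C)=CCC[C@H](C)CCO | starting material
5 | tert-butyl{[(3S)-3,7-dimethyloct-6-en-1-yl]oxy}diphenylsilane | CC(C)=CCC[C@H](C)CCO[Si](c1ccccc1)(c1ccccc1)C(C)(C)C | intermediate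
6 | (2E,6S)-8-[(tert-butyldiphenylsilyl)oxy]-2,6-dimethyloct-2-en-1-ol | OC/C(C)=C/CC[C@H](C)CCO[Si](c1ccccc1)(c1ccccc1)C(C)(C)C | intermediate
7 | {[(3S,6E)-8-bromo-3,7-dimethyloct-6-en-1-yl]oxy}(tert-butyl)diphenylsilane | BrC/C(C)=C/CC[C@H](C)CCO[Si](c1ccccc1)(c1ccccc1)C(C)(C)C | intermediate
8 | dilithiated sulfone (O-lithio, α-sulfonyl C-lithio derivative of 3) | [Li]OC/C(C)=C/CC/C(C)=C/C([Li])S(=O)(=O)c1ccccc1 | intermediate (not isolated)
9 | (2E,6E,10E,14S)-16-[(tert-butyldiphenylsilyl)oxy]-2,6,10,14-tetramethyl-8-(phenylsulfonyl)hexadeca-2,6,10-trien-1-ol, both C8 epimers | OC/C(C)=C/CC/C(C)=C/C(C/C(C)=C/CC[C@H](C)CCO[Si](c1ccccc1)(c1ccccc1)C(C)(C)C)S(=O)(=O)c1ccccc1 | intermediate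
10 | (2E,6E,10E,14S)-16-[(tert-butyldiphenylsilyl)oxy]-2,6,10,14-tetramethylhexadeca-2,6,10-trien-1-ol | OC/C(C)=C/CC/C(C)=C/CC/C(C)=C/CC[C@H](C)CCO[Si](c1ccccc1)(c1ccccc1)C(C)(C)C | intermediate
11 | [(2R,3R)-3-{(3E,7E,11S)-13-[(tert-butyldiphenylsilyl)oxy]-3,7,11-trimethyltrideca-3,7-dien-1-yl}-2-methyloxiran-2-yl]methanol | OC[C@@]1(C)O[C@@H]1CC/C(C)=C/CC/C(C)=C/CC[C@H](C)CCO[Si](c1ccccc1)(c1ccccc1)C(C)(C)C | intermediate
12 | (1S,2R,4aS,5R,8aS)-5-{(3S)-5-[(tert-butyldiphenylsilyl)oxy]-3-methylpentyl}-1-(hydroxymethyl)-1,4a-dimethyl-6-methylidenedecahydronaphthalen-2-ol (trans-decalin; 2-OH and CH2OH equatorial; 1-methyl axial and cis to the angular methyl) | OC[C@@]1(C)[C@H](O)CC[C@]2(C)[C@@H]1CCC(=C)[C@H]2CC[C@H](C)CCO[Si](c1ccccc1)(c1ccccc1)C(C)(C)C | intermediate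
13 | 3,18-cyclic thionocarbonate of 12 (six-membered 1,3-dioxane-2-thione trans-fused to ring A; other stereocentres as in 12) | S=C1OC[C@@]2(C)[C@H](O1)CC[C@]3(C)[C@@H]2CCC(=C)[C@H]3CC[C@H](C)CCO[Si](c1ccccc1)(c1ccccc1)C(C)(C)C | intermediate
14 | stannyl thiolcarbonate: 15 carrying C(=O)SSnBu3 on the C18 oxygen | CCCC[Sn](CCCC)(CCCC)SC(=O)OC[C@@]1(C)CCC[C@]2(C)[C@@H]1CCC(=C)[C@H]2CC[C@H](C)CCO[Si](c1ccccc1)(c1ccccc1)C(C)(C)C | intermediate (not isolated)
15 | [(1S,4aS,5R,8aS)-5-{(3S)-5-[(tert-butyldiphenylsilyl)oxy]-3-methylpentyl}-1,4a-dimethyl-6-methylidenedecahydronaphthalen-1-yl]methanol | OC[C@@]1(C)CCC[C@]2(C)[C@@H]1CCC(=C)[C@H]2CC[C@H](C)CCO[Si](c1ccccc1)(c1ccccc1)C(C)(C)C | intermediate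
16 | (1S,2S,4aS,5S,8aR)-1-{(3S)-5-[(tert-butyldiphenylsilyl)oxy]-3-methylpentyl}-5-(hydroxymethyl)-2,5,8a-trimethyldecahydronaphthalen-2-ol | OC[C@@]1(C)CCC[C@]2(C)[C@@H]1CC[C@](C)(O)[C@H]2CC[C@H](C)CCO[Si](c1ccccc1)(c1ccccc1)C(C)(C)C | intermediate
17 | angelic acid, (2Z)-2-methylbut-2-enoic acid | C/C=C(/C)C(=O)O | starting material
18 | mixed anhydride of angelic acid and 2,4,6-trichlorobenzoic acid | C/C=C(/C)C(=O)OC(=O)c1c(Cl)cc(Cl)cc1Cl | intermediate (not isolated)
19 | [(1S,4aR,5S,6S,8aS)-5-{(3S)-5-[(tert-butyldiphenylsilyl)oxy]-3-methylpentyl}-6-hydroxy-1,4a,6-trimethyldecahydronaphthalen-1-yl]methyl (2Z)-2-methylbut-2-enoate | C/C=C(/C)C(=O)OC[C@@]1(C)CCC[C@]2(C)[C@@H]1CC[C@](C)(O)[C@H]2CC[C@H](C)CCO[Si](c1ccccc1)(c1ccccc1)C(C)(C)C | intermediate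
20 | [(1S,4aR,5S,6S,8aS)-6-hydroxy-5-[(3S)-5-hydroxy-3-methylpentyl]-1,4a,6-trimethyldecahydronaphthalen-1-yl]methyl (2Z)-2-methylbut-2-enoate | C/C=C(/C)C(=O)OC[C@@]1(C)CCC[C@]2(C)[C@@H]1CC[C@](C)(O)[C@H]2CC[C@H](C)CCO | intermediate
21 | (3S)-5-[(1S,2S,4aS,5S,8aR)-2-hydroxy-2,5,8a-trimethyl-5-({[(2Z)-2-methylbut-2-enoyl]oxy}methyl)decahydronaphthalen-1-yl]-3-methylpentanoic acid | C/C=C(/C)C(=O)OC[C@@]1(C)CCC[C@]2(C)[C@@H]1CC[C@](C)(O)[C@H]2CC[C@H](C)CC(=O)O | target

**Step count and risks**

Total: 15 steps. Longest linear sequence: 13 steps (4 to 21 through steps 3–15).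

Steps most likely to fail:

1. Step 9. The prochiral C4 radical may rotate about C3–C4 faster than it cyclises, so facial control at C4 rests on the titanium chelate and may be incomplete. The radical may also be reduced by a second titanium centre and lose a β-oxygen before ring closure, and the termination may give endocyclic olefin isomers. Fallback (cationic, stereospecific at C4): starting from 11, the primary hydroxyl would be capped (TESCl, imidazole, CH2Cl2) to give the triethylsilyl ether F1. Treatment of F1 with MeAlCl2 in CH2Cl2 at −78 °C should open the epoxide with concerted anti attack of the C5=C10 olefin, which transfers the E geometry to C4 without a free radical, and after separation from endocyclic olefin isomers would give the 3-hydroxy 18-triethylsilyl ether F2. Cleavage of the triethylsilyl group (PPTS, MeOH) would rejoin the route at 12.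

2. Step 12. Dioxygen capture of the C8 radical on the wrong face (giving the axial alcohol) or simple reduction of the radical to the C8–H compound may compete. Fallback (epoxidation, then hydride opening): starting from 15, mCPBA with NaHCO3 in CH2Cl2 at 0 °C should attack the exocyclic olefin from the face opposite the axial C10 methyl and give the spiro-epoxide F3. LiBHEt3 in THF would then deliver hydride to the unhindered epoxide CH2 and rejoin the route at 16.

3. Step 11. Fragmentation of the cyclic thionocarbonate toward the primary C18 side, or reduction of the thiocarbonyl group without C–O cleavage, may compete. Fallback (acyclic deoxygenation with a protected C18 hydroxyl): starting from 12, selective acetylation of the primary hydroxyl (AcCl, 2,4,6-collidine, CH2Cl2, −78 °C) would give the 18-monoacetate F4. Phenyl chlorothionoformate with pyridine and DMAP would convert the C3 hydroxyl into the phenyl thionocarbonate F5. Bu3SnH and AIBN in toluene at 110 °C would give the 3-deoxy acetate F6, and K2CO3 in MeOH would rejoin the route at 15.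

**Further compounds**

F1 | step 9 | triethylsilyl ether of 11, {[(2R,3R)-3-{(3E,7E,11S)-13-[(tert-butyldiphenylsilyl)oxy]-3,7,11-trimethyltrideca-3,7-dien-1-yl}-2-methyloxiran-2-yl]methoxy}triethylsilane | CC[Si](CC)(CC)OC[C@@]1(C)O[C@@H]1CC/C(C)=C/CC/C(C)=C/CC[C@H](C)CCO[Si](c1ccccc1)(c1ccccc1)C(C)(C)C
F2 | step 9 | 18-O-triethylsilyl ether of 12 (3-hydroxyl free) | CC[Si](CC)(CC)OC[C@@]1(C)[C@H](O)CC[C@]2(C)[C@@H]1CCC(=C)[C@H]2CC[C@H](C)CCO[Si](c1ccccc1)(c1ccccc1)C(C)(C)C
F3 | step 12 | spiro-epoxide of 15 at C8/C17, oxygen equatorial and anti to the C10 methyl | OC[C@@]1(C)CCC[C@]2(C)[C@@H]1CC[C@@]3(CO3)[C@H]2CC[C@H](C)CCO[Si](c1ccccc1)(c1ccccc1)C(C)(C)C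
F4 | step 11 | 18-O-acetate of 12 | CC(=O)OC[C@@]1(C)[C@H](O)CC[C@]2(C)[C@@H]1CCC(=C)[C@H]2CC[C@H](C)CCO[Si](c1ccccc1)(c1ccccc1)C(C)(C)C
F5 | step 11 | 18-O-acetyl-3-O-(phenoxythiocarbonyl) derivative of 12 | CC(=O)OC[C@@]1(C)[C@H](OC(=S)Oc3ccccc3)CC[C@]2(C)[C@@H]1CCC(=C)[C@H]2CC[C@H](C)CCO[Si](c1ccccc1)(c1ccccc1)C(C)(C)C
F6 | step 11 | acetate of 15 | CC(=O)OC[C@@]1(C)CCC[C@]2(C)[C@@H]1CCC(=C)[C@H]2CC[C@H](C)CCO[Si](c1ccccc1)(c1ccccc1)C(C)(C)C
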